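**A direct plan and its weak points**

A direct plan would join the rings by a copper-mediated Ullmann condensation of 3,6-dichloro-2-methoxybenzoic acid A1 with 2-hydroxy-3-(hydroxymethyl)-5-methylbenzaldehyde A2, the latter made by partial oxidation of 2,6-bis(hydroxymethyl)-4-methylphenol A3.
The formyl group of the resulting ether 3-chloro-6-[2-formyl-6-(hydroxymethyl)-4-methylphenoxy]-2-methoxybenzoic acid A4 would then be turned into a phenol by Dakin oxidation, giving 3-chloro-6-[2-hydroxy-6-(hydroxymethyl)-4-methylphenoxy]-2-methoxybenzoic acid A5.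
The diol side chain and its stereocentre would be built last, on the remaining aryl chloride of A5, from 2-methylbut-3-en-2-ol A6 under palladium catalysis.
First weak point, the Ullmann condensation of A1 with A2 to give A4: a doubly ortho-substituted, formyl-deactivated phenoxide would have to displace one of two aryl chlorides at high temperature beside a free aldehyde and a benzylic alcohol, with site selectivity resting on a carboxylate effect alone.
Second weak point, the final arylation/hydroxylation of alkene A6 by aryl chloride A5: it would set the only stereocentre in the last step, on an unprotected polyfunctional substrate, by a transformation without precedent whose sense and level of induction cannot be predicted.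
Third weak point, the partial oxidation of the symmetric diol A3 to A2: stopping after one of two equivalent benzylic alcohols is a statistical desymmetrisation at the very start.

**Retrosynthetic overview of the new route**

Ring A (the benzoic acid ring) carries CO2H at C1 and the aryl ether oxygen at C6 on neighbouring carbons, with OMe at C2 beside them; this pair is cut back to an aryne (C1≡C6), the phenoxide of ring B and carbon dioxide.
The three components would combine in one operation that forms C6–O and C1–CO2H; the C2 methoxy group beside the triple bond sends the phenoxide to C6 and the carbanion to C1.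
No ring is closed: both benzene rings are bought and ring A is carried as a silylaryl triflate. The side-chain stereocentre is set first, by asymmetric transfer hydrogenation of a simple β-hydroxy aryl ketone, and carried as a silyl ether.
This removes the hot copper coupling of a hindered phenol (an aryne should accept it at 0 °C), the late unprecedented stereocentre (set in step 3 by a standard reduction) and the statistical oxidation (the two oxygens of ring B are told apart by chelation to a formyl group). The acid is formed free, so no hindered ester has to be hydrolysed.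

Key step: step 11

Assumption: the sense of induction in step 3 is assigned by analogy with acetophenone [(R,R)-ligand gives the (R)-carbinol]; if the first run shows the opposite, the (S,S)-ligand is used.

**Route**

Step 1
Reactants: 1 1-(4-hydroxy-2-methoxyphenyl)ethan-1-one
Product: 2 4-acetyl-3-methoxyphenyl N-(propan-2-yl)carbamate
Conditions: i-PrNCO (1.5 equiv), Et3N (0.2 equiv), CH2Cl2, rt
Reagents that add atoms: isopropyl isocyanate, SMILES CC(C)N=C=O
Why: Base-catalysed addition of the phenol to the isocyanate (carbamoylation); the carbamate masks the para-phenol so that the later benzylic carbinol cannot form a quinone methide, and it is the directing group for step 5; no stereocentre is involved.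

Step 2
Reactants: 2 4-acetyl-3-methoxyphenyl N-(propan-2-yl)carbamate; 3 acetone
Product: 5 4-(3-hydroxy-3-methylbutanoyl)-3-methoxyphenyl N-(propan-2-yl)carbamate, via bis-silylated enol silane 4 (not isolated)
Conditions: TMSOTf (2.2 equiv), Et3N (2.5 equiv), CH2Cl2, 0 °C; pentane, filtration, evaporation; then acetone (3 equiv), TiCl4 (1.1 equiv), CH2Cl2, −78 °C; H2O
Reagents that add atoms: none
Why: Mukaiyama aldol addition of the enol silane of an aryl methyl ketone to acetone under TiCl4 (the classic acetophenone/acetone case), which needs no strong base that could eliminate the N–H carbamate; the N–Si bond and the titanium aldolate are hydrolysed on work-up and no stereocentre is formed.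

Step 3
Reactants: 5 4-(3-hydroxy-3-methylbutanoyl)-3-methoxyphenyl N-(propan-2-yl)carbamate
Product: 6 4-[(1R)-1,3-dihydroxy-3-methylbutyl]-3-methoxyphenyl N-(propan-2-yl)carbamate
Conditions: RuCl[(R,R)-TsDPEN](p-cymene) (1 mol %), HCO2H/Et3N (5:2), EtOAc, 30 °C
Reagents that add atoms: none
Why: Noyori asymmetric transfer hydrogenation of an aryl ketone, in which hydride and proton are delivered in an outer-sphere six-membered transition state while a CH–π contact between p-cymene and the aryl ring fixes the face, so that the (R,R)-ligand should give the (1R)-carbinol as it gives (R)-1-phenylethanol; the formate medium is too weakly basic for retro-aldol cleavage.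

Step 4
Reactants: 6 4-[(1R)-1,3-dihydroxy-3-methylbutyl]-3-methoxyphenyl N-(propan-2-yl)carbamate
Product: 7 3-methoxy-4-[(1R)-3-methyl-1,3-bis(triethylsilyloxy)butyl]phenyl N-(propan-2-yl)carbamate
Conditions: TESOTf (2.5 equiv), 2,6-lutidine (4 equiv), CH2Cl2, −78 to 0 °C; H2O
Reagents that add atoms: triethylsilyl trifluoromethanesulfonate, SMILES CC[Si](CC)(CC)OS(=O)(=O)C(F)(F)F
Why: Silyl triflate/hindered base silylation caps the secondary benzylic and the tertiary hydroxyl as triethylsilyl ethers, which are inert to butyllithium and removable by fluoride at the end; no C–O bond at the stereocentre is broken, and a silyl ether lost later would still converge on the target in step 13.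

Step 5
Reactants: 7 3-methoxy-4-[(1R)-3-methyl-1,3-bis(triethylsilyloxy)butyl]phenyl N-(propan-2-yl)carbamate
Product: 10 3-methoxy-4-[(1R)-3-methyl-1,3-bis(triethylsilyloxy)butyl]-2-(trimethylsilyl)phenyl N-(propan-2-yl)carbamate, via N-silyl carbamate 8 (not isolated), via ring-silylated N-silyl carbamate 9 (not isolated)
Conditions: TMSOTf (1.1 equiv), TMEDA (1.1 equiv), Et2O, 0 °C to rt; then TMEDA (2.2 equiv), n-BuLi (2.2 equiv), −78 °C; TMSCl (3 equiv), −78 °C to rt; H2O
Reagents that add atoms: chlorotrimethylsilane, SMILES C[Si](C)(C)Cl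
Why: Directed ortho-metalation of an O-aryl N-isopropylcarbamate protected in situ on nitrogen (Snieckus–Hoppe type): lithium goes to the C–H flanked by the carbamate oxygen and OMe, the site activated by both groups, and is trapped by TMSCl; the N–Si bond is hydrolysed on work-up and the product should show two ortho-coupled ring protons.

Step 6
Reactants: 10 3-methoxy-4-[(1R)-3-methyl-1,3-bis(triethylsilyloxy)butyl]-2-(trimethylsilyl)phenyl N-(propan-2-yl)carbamate
Product: 12 3-methoxy-4-[(1R)-3-methyl-1,3-bis(triethylsilyloxy)butyl]-2-(trimethylsilyl)phenyl trifluoromethanesulfonate, via phenol 11 (not isolated)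
Conditions: DBU (1.5 equiv), Et2NH (1.3 equiv), MeCN, 40 °C; then PhNTf2 (1.5 equiv), rt
Reagents that add atoms: N-phenylbis(trifluoromethanesulfonimide), SMILES O=S(=O)(N(c1ccccc1)S(=O)(=O)C(F)(F)F)C(F)(F)F
Why: One-pot carbamate cleavage and triflation: DBU removes the N–H proton, E1cB loss of isopropyl isocyanate (scavenged by diethylamine as a urea) frees the phenoxide, and PhNTf2 triflates it in the same flask before it can expel the para-benzylic silanolate; this gives the Kobayashi-type aryne precursor.

Step 7
Reactants: 13 2-hydroxy-3-methoxy-5-methylbenzaldehyde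
Product: 14 2,3-dihydroxy-5-methylbenzaldehyde
Conditions: BBr3 (2.5 equiv), CH2Cl2, −78 to 0 °C; H2O
Reagents that add atoms: none
Why: Lewis acid cleavage of an aryl methyl ether by boron tribromide, as in the conversion of ortho-vanillin into 2,3-dihydroxybenzaldehyde; the aldehyde survives at low temperature.

Step 8
Reactants: 14 2,3-dihydroxy-5-methylbenzaldehyde
Product: 15 3-(benzyloxy)-2-hydroxy-5-methylbenzaldehyde
Conditions: NaH (2.2 equiv), DMSO/THF, rt; BnBr (1.0 equiv); aq. HCl
Reagents that add atoms: benzyl bromide, SMILES BrCc1ccccc1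
Why: Williamson etherification of the dianion: the 2-oxide is conjugated with the formyl group and chelated to sodium, so one equivalent of benzyl bromide is taken by the more nucleophilic 3-oxide, which tells the two catechol oxygens apart without any statistical step.

Step 9
Reactants: 15 3-(benzyloxy)-2-hydroxy-5-methylbenzaldehyde
Product: 16 2-(benzyloxy)-6-(hydroxymethyl)-4-methylphenol
Conditions: NaBH4 (1 equiv), MeOH/THF, 0 °C
Reagents that add atoms: none
Why: Borohydride reduction of the aldehyde to the benzylic alcohol; nothing else in the molecule is reducible under these conditions.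

Step 10
Reactants: 16 2-(benzyloxy)-6-(hydroxymethyl)-4-methylphenol
Product: 17 2-(benzyloxy)-6-{[(tert-butyldimethylsilyl)oxy]methyl}-4-methylphenol
Conditions: TBSCl (1.05 equiv), imidazole (2.0 equiv), CH2Cl2, 0 °C
Reagents that add atoms: tert-butyldimethylsilyl chloride, SMILES CC(C)(C)[Si](C)(C)Cl
Why: Selective silylation of the primary alcohol in preference to the hydrogen-bonded phenol flanked by two ortho substituents (as for salicyl alcohol), which leaves the phenol free as the nucleophile of step 11.

Step 11
Reactants: 12 3-methoxy-4-[(1R)-3-methyl-1,3-bis(triethylsilyloxy)butyl]-2-(trimethylsilyl)phenyl trifluoromethanesulfonate; 17 2-(benzyloxy)-6-{[(tert-butyldimethylsilyl)oxy]methyl}-4-methylphenol; 18 carbon dioxide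
Product: 22 6-[2-(benzyloxy)-6-{[(tert-butyldimethylsilyl)oxy]methyl}-4-methylphenoxy]-2-methoxy-3-[(1R)-3-methyl-1,3-bis(triethylsilyloxy)butyl]benzoic acid, via potassium phenoxide 19 (not isolated), via aryne 20 (not isolated), via aryl potassium adduct 21 (not isolated)
Conditions: 17 (1.5 equiv), KH (1.5 equiv), THF, 0 °C; 18-crown-6 (3 equiv), KF (3 equiv), CO2 (1 atm); 12 added over 2 h, 0 °C to rt; AcOH, H2O
Reagents that add atoms: none
Why: Proposed new method: a three-component coupling of an aryne, a phenoxide and carbon dioxide, in which fluoride attacks the ring silicon of 12 and triflate leaves to give aryne 20, phenoxide 19 adds to C6, and the aryl anion 21 formed at C1 is carboxylated by the CO2 that saturates the solution. The closest known reaction types are the aryne/amine/CO2 three-component coupling to anthranilic acids, the fluoride-induced O-arylation of phenols by silylaryl triflates, and the trapping of the same kind of ortho-aryloxy aryl anion by an ester carbonyl in the aryne route to xanthones; carboxylation of 2,6-dialkoxyphenyl anions by CO2 is standard. No ring is closed and no stereocentre is formed, and the (1R) silyl ether is not touched. The step needs regioselectivity, which the C2 methoxy group beside the triple bond secures: its inductive pull distorts the aryne so that the remote carbon C6 is the more electrophilic one and the negative charge builds up at C1 next to oxygen, while the C3 side chain turns the O-methyl group toward C1 and adds a steric bias in the same direction. It needs O-arylation, secured by the substituents at both ortho positions and the para position of the phenoxide, and it needs carboxylation to outrun protonation, secured by the absence of any O–H or N–H (phenol fully deprotonated by KH, THF in place of acetonitrile) and by a low aryne concentration with the phenoxide in excess. The reversibly formed aryl carbonate of the phenoxide should act only as a reservoir, and the hindered carboxylate product is too poor a nucleophile to compete for the aryne.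

Step 12
Reactants: 22 6-[2-(benzyloxy)-6-{[(tert-butyldimethylsilyl)oxy]methyl}-4-methylphenoxy]-2-methoxy-3-[(1R)-3-methyl-1,3-bis(triethylsilyloxy)butyl]benzoic acid
Product: 23 6-[2-hydroxy-6-{[(tert-butyldimethylsilyl)oxy]methyl}-4-methylphenoxy]-2-methoxy-3-[(1R)-3-methyl-1,3-bis(triethylsilyloxy)butyl]benzoic acid
Conditions: H2 (1 atm), Pd/C (10 wt %), EtOAc, rt
Reagents that add atoms: none
Why: Hydrogenolysis of an aryl benzyl ether, which in a non-protic solvent should be much faster than cleavage of the two benzylic silyl ethers (capped on purpose at this stage) or of the diaryl ether; the stereocentre is untouched.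

Step 13
Reactants: 23 6-[2-hydroxy-6-{[(tert-butyldimethylsilyl)oxy]methyl}-4-methylphenoxy]-2-methoxy-3-[(1R)-3-methyl-1,3-bis(triethylsilyloxy)butyl]benzoic acid
Product: 24 3-[(1R)-1,3-dihydroxy-3-methylbutyl]-6-[2-hydroxy-6-(hydroxymethyl)-4-methylphenoxy]-2-methoxybenzoic acid (CNP0452050.1)
Conditions: TBAF (6 equiv), AcOH (6 equiv), THF, 0 °C to rt
Reagents that add atoms: none
Why: Fluoride-induced cleavage of all three silyl ethers in buffered, non-acidic medium, chosen because the electron-rich benzylic carbinol (ortho-OMe, para-OAr) would ionise and racemise under acid; only Si–O bonds are broken, so the (1R) configuration set in step 3 is delivered unchanged.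

**Compound list**

1 | 1-(4-hydroxy-2-methoxyphenyl)ethan-1-one | CC(=O)c1ccc(O)cc1OC | starting material
2 | 4-acetyl-3-methoxyphenyl N-(propan-2-yl)carbamate | CC(=O)c1ccc(OC(=O)NC(C)C)cc1OC | intermediate
3 | acetone | CC(C)=O | starting material
4 | 3-methoxy-4-[1-(trimethylsilyloxy)ethenyl]phenyl N-(propan-2-yl)-N-(trimethylsilyl)carbamate (not isolated) | C=C(O[Si](C)(C)C)c1ccc(OC(=O)N(C(C)C)[Si](C)(C)C)cc1OC | intermediate
5 | 4-(3-hydroxy-3-methylbutanoyl)-3-methoxyphenyl N-(propan-2-yl)carbamate | CC(C)(O)CC(=O)c1ccc(OC(=O)NC(C)C)cc1OC | intermediate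
6 | 4-[(1R)-1,3-dihydroxy-3-methylbutyl]-3-methoxyphenyl N-(propan-2-yl)carbamate | COc1cc(OC(=O)NC(C)C)ccc1[C@H](O)CC(C)(C)O | intermediate
7 | 3-methoxy-4-[(1R)-3-methyl-1,3-bis(triethylsilyloxy)butyl]phenyl N-(propan-2-yl)carbamate | COc1cc(OC(=O)NC(C)C)ccc1[C@H](O[Si](CC)(CC)CC)CC(C)(C)O[Si](CC)(CC)CC | intermediate
8 | 3-methoxy-4-[(1R)-3-methyl-1,3-bis(triethylsilyloxy)butyl]phenyl N-(propan-2-yl)-N-(trimethylsilyl)carbamate (not isolated) | COc1cc(OC(=O)N(C(C)C)[Si](C)(C)C)ccc1[C@H](O[Si](CC)(CC)CC)CC(C)(C)O[Si](CC)(CC)CC | intermediate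
9 | 3-methoxy-4-[(1R)-3-methyl-1,3-bis(triethylsilyloxy)butyl]-2-(trimethylsilyl)phenyl N-(propan-2-yl)-N-(trimethylsilyl)carbamate (not isolated) | COc1c([Si](C)(C)C)c(OC(=O)N(C(C)C)[Si](C)(C)C)ccc1[C@H](O[Si](CC)(CC)CC)CC(C)(C)O[Si](CC)(CC)CC | intermediate
10 | 3-methoxy-4-[(1R)-3-methyl-1,3-bis(triethylsilyloxy)butyl]-2-(trimethylsilyl)phenyl N-(propan-2-yl)carbamate | COc1c([Si](C)(C)C)c(OC(=O)NC(C)C)ccc1[C@H](O[Si](CC)(CC)CC)CC(C)(C)O[Si](CC)(CC)CC | intermediate
11 | 3-methoxy-4-[(1R)-3-methyl-1,3-bis(triethylsilyloxy)butyl]-2-(trimethylsilyl)phenol (not isolated) | COc1c([Si](C)(C)C)c(O)ccc1[C@H](O[Si](CC)(CC)CC)CC(C)(C)O[Si](CC)(CC)CC | intermediate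
12 | 3-methoxy-4-[(1R)-3-methyl-1,3-bis(triethylsilyloxy)butyl]-2-(trimethylsilyl)phenyl trifluoromethanesulfonate | COc1c([Si](C)(C)C)c(OS(=O)(=O)C(F)(F)F)ccc1[C@H](O[Si](CC)(CC)CC)CC(C)(C)O[Si](CC)(CC)CC | intermediate
13 | 2-hydroxy-3-methoxy-5-methylbenzaldehyde | COc1cc(C)cc(C=O)c1O | starting material
14 | 2,3-dihydroxy-5-methylbenzaldehyde | Cc1cc(O)c(O)c(C=O)c1 | intermediate
15 | 3-(benzyloxy)-2-hydroxy-5-methylbenzaldehyde | Cc1cc(C=O)c(O)c(OCc2ccccc2)c1 | intermediate
16 | 2-(benzyloxy)-6-(hydroxymethyl)-4-methylphenol | Cc1cc(CO)c(O)c(OCc2ccccc2)c1 | intermediate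
17 | 2-(benzyloxy)-6-{[(tert-butyldimethylsilyl)oxy]methyl}-4-methylphenol | Cc1cc(CO[Si](C)(C)C(C)(C)C)c(O)c(OCc2ccccc2)c1 | intermediate
18 | carbon dioxide | O=C=O | starting material
19 | potassium 2-(benzyloxy)-6-{[(tert-butyldimethylsilyl)oxy]methyl}-4-methylphenolate (not isolated) | Cc1cc(CO[Si](C)(C)C(C)(C)C)c([O-])c(OCc2ccccc2)c1.[K+] | intermediate
20 | 1,2-didehydro-3-methoxy-4-[(1R)-3-methyl-1,3-bis(triethylsilyloxy)butyl]benzene (aryne, not isolated) | COC1=C([C@H](O[Si](CC)(CC)CC)CC(C)(C)O[Si](CC)(CC)CC)C=CC#C1 | intermediate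
21 | {2-[2-(benzyloxy)-6-{[(tert-butyldimethylsilyl)oxy]methyl}-4-methylphenoxy]-6-methoxy-5-[(1R)-3-methyl-1,3-bis(triethylsilyloxy)butyl]phenyl}potassium (not isolated) | COc1c([C@H](O[Si](CC)(CC)CC)CC(C)(C)O[Si](CC)(CC)CC)ccc(Oc2c(OCc3ccccc3)cc(C)cc2CO[Si](C)(C)C(C)(C)C)c1[K] | intermediate
22 | 6-[2-(benzyloxy)-6-{[(tert-butyldimethylsilyl)oxy]methyl}-4-methylphenoxy]-2-methoxy-3-[(1R)-3-methyl-1,3-bis(triethylsilyloxy)butyl]benzoic acid | COc1c([C@H](O[Si](CC)(CC)CC)CC(C)(C)O[Si](CC)(CC)CC)ccc(Oc2c(OCc3ccccc3)cc(C)cc2CO[Si](C)(C)C(C)(C)C)c1C(=O)O | intermediate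
23 | 6-[2-hydroxy-6-{[(tert-butyldimethylsilyl)oxy]methyl}-4-methylphenoxy]-2-methoxy-3-[(1R)-3-methyl-1,3-bis(triethylsilyloxy)butyl]benzoic acid | COc1c([C@H](O[Si](CC)(CC)CC)CC(C)(C)O[Si](CC)(CC)CC)ccc(Oc2c(O)cc(C)cc2CO[Si](C)(C)C(C)(C)C)c1C(=O)O | intermediate
24 | 3-[(1R)-1,3-dihydroxy-3-methylbutyl]-6-[2-hydroxy-6-(hydroxymethyl)-4-methylphenoxy]-2-methoxybenzoic acid (CNP0452050.1) | COc1c([C@H](O)CC(C)(C)O)ccc(Oc2c(O)cc(C)cc2CO)c1C(=O)O | target

**Step count and risks**

Total step count: 13. Longest linear sequence: 9 steps (steps 1 to 6, then 11 to 13); ring B is made in 4 steps (7 to 10).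

The three steps most likely to fail:

1. The key coupling (step 11, proposed new method). What may go wrong is proton capture by the aryl anion before it meets CO2, or carbonation of the phenoxide that stalls its addition to the aryne. The fallback separates the two bond formations with known chemistry and sets out from 12 and 17. Fluoride-induced O-arylation of the free phenol (CsF, MeCN, rt), with the same regiochemistry, would give the diaryl ether tert-butyl{[3-(benzyloxy)-2-{3-methoxy-4-[(1R)-3-methyl-1,3-bis(triethylsilyloxy)butyl]phenoxy}-5-methylphenyl]methoxy}dimethylsilane F1. Directed ortho-lithiation of this ether at the C–H between OMe and OAr, the site flanked by two oxygens (n-BuLi, TMEDA, THF, −40 to 0 °C), and a CO2 quench would come back to the route at 22.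

2. The debenzylation (step 12). What may go wrong is over-reduction, that is hydrogenolysis of the benzylic C–O bonds or loss of triethylsilyl groups on the palladium surface. The fallback replaces hydrogenolysis by a π-allyl palladium deprotection and sets out from 14. Allyl bromide in place of benzyl bromide under the conditions of step 8 would give 2-hydroxy-5-methyl-3-(prop-2-en-1-yloxy)benzaldehyde F2. Reduction as in step 9 would give 2-(hydroxymethyl)-4-methyl-6-(prop-2-en-1-yloxy)phenol F3. Silylation as in step 10 would give 2-{[(tert-butyldimethylsilyl)oxy]methyl}-4-methyl-6-(prop-2-en-1-yloxy)phenol F4. The coupling of step 11 with 12 would give 6-[2-{[(tert-butyldimethylsilyl)oxy]methyl}-4-methyl-6-(prop-2-en-1-yloxy)phenoxy]-2-methoxy-3-[(1R)-3-methyl-1,3-bis(triethylsilyloxy)butyl]benzoic acid F5. Pd(PPh3)4 and morpholine in THF at rt would then remove the allyl group and come back to the route at 23.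

3. The asymmetric reduction (step 3). What may go wrong is poor facial selectivity caused by the ortho-methoxy group and the free β-hydroxyl, or slow hydride transfer to the electron-rich ketone. The fallback changes the element of stereocontrol and sets out from 5. Inner-sphere hydrogenation with RuCl2[(S)-BINAP] and H2 (50 atm) in MeOH, in which the tertiary hydroxyl binds ruthenium in a six-membered chelate (as in the hydrogenation of β-hydroxy ketones and β-keto esters), would come back to the route at 6. The ligand antipode would be fixed in the first run.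

**Further compounds**

F1 | step 11 | tert-butyl{[3-(benzyloxy)-2-{3-methoxy-4-[(1R)-3-methyl-1,3-bis(triethylsilyloxy)butyl]phenoxy}-5-methylphenyl]methoxy}dimethylsilane | COc1cc(Oc2c(OCc3ccccc3)cc(C)cc2CO[Si](C)(C)C(C)(C)C)ccc1[C@H](O[Si](CC)(CC)CC)CC(C)(C)O[Si](CC)(CC)CC
F2 | step 12 | 2-hydroxy-5-methyl-3-(prop-2-en-1-yloxy)benzaldehyde | C=CCOc1cc(C)cc(C=O)c1O
F3 | step 12 | 2-(hydroxymethyl)-4-methyl-6-(prop-2-en-1-yloxy)phenol | C=CCOc1cc(C)cc(CO)c1O
F4 | step 12 | 2-{[(tert-butyldimethylsilyl)oxy]methyl}-4-methyl-6-(prop-2-en-1-yloxy)phenol | C=CCOc1cc(C)cc(CO[Si](C)(C)C(C)(C)C)c1O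
F5 | step 12 | 6-[2-{[(tert-butyldimethylsilyl)oxy]methyl}-4-methyl-6-(prop-2-en-1-yloxy)phenoxy]-2-methoxy-3-[(1R)-3-methyl-1,3-bis(triethylsilyloxy)butyl]benzoic acid | COc1c([C@H](O[Si](CC)(CC)CC)CC(C)(C)O[Si](CC)(CC)CC)ccc(Oc2c(OCC=C)cc(C)cc2CO[Si](C)(C)C(C)(C)C)c1C(=O)O
F0 | step 3 | none | none
A1 | direct plan | 3,6-dichloro-2-methoxybenzoic acid | COc1c(Cl)ccc(Cl)c1C(=O)O
A2 | direct plan | 2-hydroxy-3-(hydroxymethyl)-5-methylbenzaldehyde | Cc1cc(CO)c(O)c(C=O)c1
A3 | direct plan | 2,6-bis(hydroxymethyl)-4-methylphenol | Cc1cc(CO)c(O)c(CO)c1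
A4 | direct plan | 3-chloro-6-[2-formyl-6-(hydroxymethyl)-4-methylphenoxy]-2-methoxybenzoic acid | COc1c(Cl)ccc(Oc2c(C=O)cc(C)cc2CO)c1C(=O)O
A5 | direct plan | 3-chloro-6-[2-hydroxy-6-(hydroxymethyl)-4-methylphenoxy]-2-methoxybenzoic acid | COc1c(Cl)ccc(Oc2c(O)cc(C)cc2CO)c1C(=O)O
A6 | direct plan | 2-methylbut-3-en-2-ol | C=CC(C)(C)O
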